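# Proposed total synthesis of CNP0332980.1 (compound 47)

## The problem

Compound 47 is built from two 3,4-dihydro-2H-cyclohepta[b]pyran units, each a tropolone fused to a dihydropyran through the enol-ether bond C4a=C9a, joined from C2 to C2' by an (E,E)-buta-1,3-diene. It carries three stereocentres: C2 and C3 of the methylated (left) pyran, which are R,R and trans, and C2' of the right pyran, which is R. C2 and C3 are neighbours and can be set together, but four sp2 carbons separate the two pyrans, so neither half can control the other and each needs its own source of absolute configuration. Each C2–O bond is an allylic (in 47 a dienylic) ether of a vinylogous acid, so acids, Lewis acids and zerovalent palladium can ionise it and scramble C2. The free tropolones chelate metals and are ambident, and the α-alkoxy aldehydes needed to build the diene epimerise under base, so the tropolones must stay masked and basic olefinations at C2 are excluded. The tropolone substitution is fixed: methyl on C5 next to the ring-fusion carbon, the two oxygens on C7 and C8, and hydrogen on C6 and C9. The feature that opens the route is the shared C4a=C9a bond: a 3,4-dihydro-2H-pyran with acetyl on C5 and formyl on C6 already holds C4a, C9a, C5 (with its methyl) and C9, and the missing C6–C7–C8 unit with both oxygens is a methoxyacetone equivalent.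

## Retrosynthesis

**47 to 46.** The two O–CH3 bonds are cut last. The tropolone oxygens are equivalent through tautomerism, so the bis(methyl ether) 46 leads to 47 whichever oxygen carries the methyl group. The forward step must unmask two vinylogous esters without acid reaching the dienylic C2–O bonds.

**46 to 24 and 45.** The central C–C single bond of the diene is cut, giving alkenylstannane 24 and alkenyl iodide 45. A C=C disconnection by olefination would place a carbanion β to the ring oxygen (E1cB opening of the pyran) or expose an epimerisable α-alkoxy aldehyde to base. A palladium-catalysed union would put the product in contact with a metal that can ionise its C2–O bonds. A copper-mediated stannane/iodide coupling avoids both, and each fragment holds one tropolone and its own stereocentres.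

**24 and 45 to 18 and 42.** Each alkenyl–metal or alkenyl–halogen unit is cut at its C=C bond back to aldehydes 20 and 44, and these through alcohols 19 and 43 to the silyl ethers 18 and 42. Chromium-mediated one-carbon olefinations are non-basic and E-selective, which is what an α-alkoxy aldehyde needs. The gem-dibromo tin reagent 23 comes from 21.

**18 to 15 and 2; 42 to 39 and 2 (key disconnection).** Two ring bonds of each tropolone are cut: C9–C8 and C5–C6. This removes the whole seven-membered ring and leaves keto aldehydes 15 and 39 and the three-carbon phosphonate 2 (from 1). Against buying or making a substituted tropolone and attaching the pyran later, this cut places methyl, carbonyl and methoxy unambiguously and keeps the ring-fusion bond intact. The forward reaction must olefinate the aldehyde first, choose the right aldol donor, and close a seven-membered ring.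

**15 to 9; 39 to 33.** The acetyl–C5 bond is cut to bromo enals 13 and 37 (cross-coupling with an acetyl-anion equivalent), the C5–Br bond to enals 11 and 35, and the formyl–C6 bond to the plain cyclic enol ethers 9 and 33. The order matters: C6 is functionalised by lithiation while the ring is still a simple enol ether, and C5 is functionalised afterwards by electrophilic bromination, so no step has to differentiate two methyl groups or two carbonyls.

**9 to 3.** The enol ether comes from lactol 7 by dehydration, the lactol from homoallylic alcohol 5 by hydroformylation (one carbon added, ring closed spontaneously), and 5 from silyl glycidyl ether 4 and thus from glycidol 3. The single stereocentre is bought, and the triisopropylsilyl group is chosen because it has no Si–CH3 group that t-BuLi could deprotonate later.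

**33 to 25.** The same lactol/hydroformylation logic leads from 33 through 31 to homoallylic alcohol 29. Its C2–C3 bond is cut by an anti-selective asymmetric crotylation of aldehyde 28, which sets both stereocentres of the left half in one step; 28 comes from diol 25 via 26.

## Roads not taken

**Alternative 1:** The cut runs through C2–C3 of both pyrans. A double Ireland–Claisen rearrangement of a mixed propionate/acetate diester, built on a chiral-pool 1,2-diol that carries two aryloxyvinyl groups, would give the dienyl diacid A1 with all three stereocentres and the (E,E)-diene in one step.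
- Merits: the stereochemical economy is better than in the chosen plan; two chair transition states replace one chiral-pool epoxide, one asymmetric crotylation and a fragment coupling.
- Weak points:
  - A C2-symmetric diol must carry two different esters in defined positions.
  - The propionate ketene acetal geometry and both enol-ether geometries must be controlled.
  - Two tropone carbonyls and two aryl bromides must survive excess amide base.
  - After A1 both pyran rings are still open, and each must be closed by forming the C4–C4a bond between a reduced acid carbon and a bromotropone, a bond formation with little precedent.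
  - The halogenated, differentially protected tropolones must be made by some other route.
- Comparison: the chosen plan is longer per stereocentre, but it builds the tropolone nucleus itself with defined regiochemistry on a pyran whose ring-fusion bond already exists.

**Alternative 2:** The cut is the O1–C2 bond of the left pyran. Pd(PPh3)4 (zerovalent palladium) would open a tropolonyl vinylcyclopropane between the vinyl-bearing and the tropolone-bearing carbon, and the ring hydroxyl would add to the allyl terminus to give A2 with an (E)-silylvinyl handle.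
- Merits: neutral ring closure; trans control of C2 by C3 through a reversible π-allyl intermediate; and a coupling handle that is already in place, which is more economical than the three steps from 18 to 24 here.
- Weak points:
  - Palladium opening of vinylcyclopropanes normally needs two acceptor groups on the carbon that becomes the carbanion, and a deprotonated hydroxytropone is electron-rich rather than accepting.
  - An enantiopure, diastereopure cyclopropane bearing a tropolone is required.
  - The right half has no C3 substituent to control C2'.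
  - The same π-allyl chemistry can later erode C2.
  - The tropolones must pre-exist.
- Comparison: the chosen plan gives up the built-in handle, but never exposes a C2–O bond to zerovalent palladium and makes the tropolone ring.

**Alternative 3:** The cut is the O1'–C2' bond of the right pyran at the last stage. The ring hydroxyl of a hydroxytropone would add to an alkene terminus while a bis-allylic hydroxyl leaves (syn-SN2'), closing the right pyran and creating the diene to give A3, which is the same compound as 46.
- Merits: this is the most convergent endgame; the chain is assembled by carbonyl additions, and the diene and the last stereocentre arise together by 1,3-chirality transfer, with no tin and no separate fragment coupling.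
- Weak points:
  - A bis-allylic alcohol ionises easily, which erodes the chirality transfer and can give regioisomeric ethers.
  - The π-acidic catalyst that activates the substrate can also re-ionise the dienylic C–O bonds of the product at both C2 and C2'.
  - The nucleophile is an acidic, ambident hydroxytropone.
  - Both tropolones must again be available preformed and differentially protected.
- Comparison: the chosen plan has the longer endgame, but forms the sensitive dienyl bis-ether under copper mediation with no ionising species, fixes C2' early from the chiral pool, and solves the tropolone construction.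

Key step: step 9

## Remarks before the route

- Remark: the two oxygens of a tropolone exchange by fast tautomerism, so 18, 42 and 46 are drawn as the 8-methoxy-7-oxo isomers that the annulation should deliver, and 47 results whichever oxygen carried the methyl group.
- Remark: compounds marked "starting material" and the reagents named under "Reagents that add atoms" are taken to be purchasable; 2 and 23 are made in steps 1 and 12.
- Remark: 2 is racemic; its stereocentre becomes sp2 in steps 9 and 22.

## Route

Step 1
Reactants: 1 dimethyl (1-diazo-2-oxopropyl)phosphonate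
Product: 2 dimethyl (1-methoxy-2-oxopropyl)phosphonate
Conditions: MeOH, Rh2(OAc)4 (1 mol %), benzene, 80 °C
Reagents that add atoms: methanol, CO
Why: Rh2(OAc)4 converts the diazo compound to a rhodium carbenoid that inserts into the O–H bond of methanol (carbenoid O–H insertion), an established way to α-alkoxy phosphonates.

Step 2
Reactants: 3 (S)-glycidol
Product: 4 triisopropylsilyl (R)-glycidyl ether
Conditions: TIPSCl, imidazole, CH2Cl2, 0 °C → rt
Reagents that add atoms: triisopropylsilyl chloride, CC(C)[Si](Cl)(C(C)C)C(C)C
Why: Imidazole-promoted silylation of the primary alcohol; the stereocentre is untouched and the descriptor changes from S to R only because the silyloxymethyl group now outranks the ring carbon. Triisopropylsilyl is used because it has no Si–CH3 group for t-BuLi to deprotonate in step 6.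

Step 3
Reactants: 4 triisopropylsilyl (R)-glycidyl ether
Product: 5 (R)-1-(triisopropylsilyloxy)pent-4-en-2-ol
Conditions: CH2=CHMgBr, CuI (10 mol %), THF, −30 °C
Reagents that add atoms: vinylmagnesium bromide, C=C[Mg]Br
Why: Copper-catalysed SN2 opening of the terminal epoxide by the Grignard reagent at the unsubstituted carbon; the stereocentre from 3 is not involved.

Step 4
Reactants: 5 (R)-1-(triisopropylsilyloxy)pent-4-en-2-ol
Product: 7 (6R)-6-[(triisopropylsilyloxy)methyl]tetrahydro-2H-pyran-2-ol, via hydroxy aldehyde 6 (not isolated)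
Conditions: Rh(CO)2(acac) (1 mol %), BiPhePhos, CO/H2 (1:1, 5 bar), THF, 60 °C
Reagents that add atoms: carbon monoxide, [C-]#[O+]
Why: Linear-selective rhodium-catalysed hydroformylation of the terminal alkene gives the δ-hydroxy aldehyde, which should close at once to the six-membered lactol (anomer mixture).

Step 5
Reactants: 7 (6R)-6-[(triisopropylsilyloxy)methyl]tetrahydro-2H-pyran-2-ol
Product: 9 (R)-2-[(triisopropylsilyloxy)methyl]-3,4-dihydro-2H-pyran, via anomeric mesylate 8 (not isolated)
Conditions: MsCl, Et3N, CH2Cl2, 0 °C → reflux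
Reagents that add atoms: none
Why: Mesylation of the lactol hydroxyl and amine-induced 1,2-elimination of the anomeric sulfonate, the lactol dehydration used for glycal-type enol ethers.

Step 6
Reactants: 9 (R)-2-[(triisopropylsilyloxy)methyl]-3,4-dihydro-2H-pyran
Product: 11 (2R)-2-[(triisopropylsilyloxy)methyl]-3,4-dihydro-2H-pyran-6-carbaldehyde, via 6-lithio enol ether 10 (not isolated)
Conditions: t-BuLi, THF, −78 → 0 °C; DMF, −78 °C → rt
Reagents that add atoms: N,N-dimethylformamide, CN(C)C=O
Why: α-Lithiation of the cyclic enol ether at the vinylic C6–H next to oxygen, then formylation of the alkenyllithium with DMF.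

Step 7
Reactants: 11 (2R)-2-[(triisopropylsilyloxy)methyl]-3,4-dihydro-2H-pyran-6-carbaldehyde
Product: 13 (2R)-5-bromo-2-[(triisopropylsilyloxy)methyl]-3,4-dihydro-2H-pyran-6-carbaldehyde, via dibromide 12 (not isolated)
Conditions: Br2, CH2Cl2, −78 °C; then Et3N, −78 °C → rt
Reagents that add atoms: bromine, BrBr
Why: Bromination–dehydrobromination as used for α-alkoxy enones: bromine adds across the enol-ether double bond and the amine removes HBr through the labile anomeric bromide, leaving bromine on C5.

Step 8
Reactants: 13 (2R)-5-bromo-2-[(triisopropylsilyloxy)methyl]-3,4-dihydro-2H-pyran-6-carbaldehyde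
Product: 15 (2R)-5-acetyl-2-[(triisopropylsilyloxy)methyl]-3,4-dihydro-2H-pyran-6-carbaldehyde, via ethoxyvinyl enal 14 (not isolated)
Conditions: tributyl(1-ethoxyvinyl)stannane, Pd(PPh3)4 (5 mol %), CuI (10 mol %), toluene, 90 °C; then 1 M HCl, THF, 0 °C → rt
Reagents that add atoms: tributyl(1-ethoxyvinyl)stannane, CCCC[Sn](CCCC)(CCCC)C(=C)OCC; water, O
Why: Stille coupling of the activated β-bromo enal with an acetyl-anion equivalent, then mild acid hydrolysis of the enol ether to the methyl ketone; the triisopropylsilyl ether should survive dilute acid.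

Step 9
Reactants: 15 (2R)-5-acetyl-2-[(triisopropylsilyloxy)methyl]-3,4-dihydro-2H-pyran-6-carbaldehyde; 2 dimethyl (1-methoxy-2-oxopropyl)phosphonate
Product: 18 (2R)-8-methoxy-5-methyl-2-[(triisopropylsilyloxy)methyl]-3,4-dihydrocyclohepta[b]pyran-7(2H)-one, via dienone 16 (not isolated), via aldol adduct 17 (not isolated)
Conditions: LiCl, DBU, MeCN, 0 °C → rt; then 50 °C
Reagents that add atoms: none
Why: Proposed new method: the lithium-chelated anion of 2 olefinates the formyl group of 15 (Horner–Wadsworth–Emmons) to dienone 16, whose α-methoxy methyl ketone is then soft-enolised and adds to the acetyl carbonyl, and loss of water from aldol 17 gives the methoxytropone. The closest known reaction types are the double aldol condensation of aromatic 1,2-dialdehydes with alkoxyacetones to benzotropolones and tandem Horner–Wadsworth–Emmons/aldol annulations. The seven-membered ring closes by a 7-(enolendo)-exo-trig aldol addition, whereas the competing five-ring Michael closure onto C6 of the pyran would be 5-(enolendo)-exo-trig and is stereoelectronically disfavoured. No stereocentre is created that survives: the carbinol carbon of 17 becomes sp2, and C2 of the pyran has no acidic hydrogen and is not touched. Three selectivities are needed: the phosphonate carbon must meet the aldehyde and not the ketone, which the much higher electrophilicity of the formyl group secures and which puts methoxy next to C9; the aldol donor must be the new methyl ketone and not the acetyl group, which is favoured because lithium chelation between its carbonyl and the α-methoxy group acidifies it while the acetyl group is a deactivated vinylogous ester, and because the hydroxyl of 17 leaves from a carbon that the ring oxygen stabilises vinylogously; and only the dienone isomer with the pyran carbon and the acyl group cis can close, which reversible conjugate addition of the amidine and reversible oxa-6π closure of the cis-dienone should supply. Aromatisation to the tropone makes the sequence irreversible.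

Step 10
Reactants: 18 (2R)-8-methoxy-5-methyl-2-[(triisopropylsilyloxy)methyl]-3,4-dihydrocyclohepta[b]pyran-7(2H)-one
Product: 19 (2R)-2-(hydroxymethyl)-8-methoxy-5-methyl-3,4-dihydrocyclohepta[b]pyran-7(2H)-one
Conditions: TBAF, AcOH, THF, 0 °C → rt
Reagents that add atoms: none
Why: Fluoride cleavage of the silyl ether, buffered with acetic acid so that the methoxytropone sees no strong base.

Step 11
Reactants: 19 (2R)-2-(hydroxymethyl)-8-methoxy-5-methyl-3,4-dihydrocyclohepta[b]pyran-7(2H)-one
Product: 20 (2R)-8-methoxy-5-methyl-7-oxo-2,3,4,7-tetrahydrocyclohepta[b]pyran-2-carbaldehyde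
Conditions: Dess–Martin periodinane, NaHCO3, CH2Cl2, 0 °C → rt
Reagents that add atoms: none
Why: Dess–Martin oxidation under buffered, non-basic conditions should keep the α-alkoxy aldehyde from epimerising; it is used at once.

Step 12
Reactants: 21 dibromomethane
Product: 23 tributyl(dibromomethyl)stannane, via dibromomethyllithium 22 (not isolated)
Conditions: LiN(i-Pr)2, THF, −78 °C; then Bu3SnCl, −78 °C → rt
Reagents that add atoms: tributyltin chloride, CCCC[Sn](Cl)(CCCC)CCCC
Why: Low-temperature deprotonation of dibromomethane and stannylation of the resulting carbenoid, the standard preparation of gem-dihalomethyl tin reagents.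

Step 13
Reactants: 20 (2R)-8-methoxy-5-methyl-7-oxo-2,3,4,7-tetrahydrocyclohepta[b]pyran-2-carbaldehyde; 23 tributyl(dibromomethyl)stannane
Product: 24 (2R)-8-methoxy-5-methyl-2-[(E)-2-(tributylstannyl)ethenyl]-3,4-dihydrocyclohepta[b]pyran-7(2H)-one
Conditions: CrCl2, LiI, THF/DMF, rt, dark
Reagents that add atoms: none
Why: Takai-type stannyl olefination: a geminal dichromium species generated from 23 by divalent chromium adds to the aldehyde and eliminates to the (E)-alkenylstannane. The conditions are non-basic, so C2 should keep its configuration, and ketones such as the tropone carbonyl do not react.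

Step 14
Reactants: 25 (Z)-but-2-ene-1,4-diol
Product: 26 (Z)-1,4-bis(triisopropylsilyloxy)but-2-ene
Conditions: TIPSCl, imidazole, DMF, rt
Reagents that add atoms: triisopropylsilyl chloride, CC(C)[Si](Cl)(C(C)C)C(C)C
Why: Imidazole-promoted silylation of both primary alcohols.

Step 15
Reactants: 26 (Z)-1,4-bis(triisopropylsilyloxy)but-2-ene
Product: 28 (triisopropylsilyloxy)acetaldehyde, via ozonide 27 (not isolated)
Conditions: O3, CH2Cl2, −78 °C; then PPh3, −78 °C → rt
Reagents that add atoms: ozone, [O-][O+]=O
Why: Ozonolysis of the symmetrical alkene with reductive work-up; each molecule of 26 gives two of 28.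

Step 16
Reactants: 28 (triisopropylsilyloxy)acetaldehyde
Product: 29 (2R,3R)-3-methyl-1-(triisopropylsilyloxy)pent-4-en-2-ol
Conditions: trans-2-butene, n-BuLi, KOt-Bu, THF, −78 → −45 °C; (+)-Ipc2BOMe, −78 °C; BF3·OEt2; 28, −78 °C; then NaOH, H2O2
Reagents that add atoms: (E)-but-2-ene, C/C=C/C
Why: Brown crotylation: the (E)-crotylborane reacts through a closed six-membered chair transition state, so the E geometry gives the anti product. The isopinocampheyl groups derived from (−)-α-pinene direct the crotyl group to the aldehyde face that gives the 2R carbinol, so C2 and C3 are both set here by the reagent.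

Step 17
Reactants: 29 (2R,3R)-3-methyl-1-(triisopropylsilyloxy)pent-4-en-2-ol
Product: 31 (5R,6R)-5-methyl-6-[(triisopropylsilyloxy)methyl]tetrahydro-2H-pyran-2-ol, via hydroxy aldehyde 30 (not isolated)
Conditions: Rh(CO)2(acac) (1 mol %), BiPhePhos, CO/H2 (1:1, 5 bar), THF, 60 °C
Reagents that add atoms: carbon monoxide, [C-]#[O+]
Why: Linear-selective hydroformylation as in step 4, helped by the allylic branch; the hydroxy aldehyde closes to the lactol and neither stereocentre is involved.

Step 18
Reactants: 31 (5R,6R)-5-methyl-6-[(triisopropylsilyloxy)methyl]tetrahydro-2H-pyran-2-ol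
Product: 33 (2R,3R)-3-methyl-2-[(triisopropylsilyloxy)methyl]-3,4-dihydro-2H-pyran, via anomeric mesylate 32 (not isolated)
Conditions: MsCl, Et3N, CH2Cl2, 0 °C → reflux
Reagents that add atoms: none
Why: Lactol dehydration through the anomeric mesylate, as in step 5.

Step 19
Reactants: 33 (2R,3R)-3-methyl-2-[(triisopropylsilyloxy)methyl]-3,4-dihydro-2H-pyran
Product: 35 (2R,3R)-3-methyl-2-[(triisopropylsilyloxy)methyl]-3,4-dihydro-2H-pyran-6-carbaldehyde, via 6-lithio enol ether 34 (not isolated)
Conditions: t-BuLi, THF, −78 → 0 °C; DMF, −78 °C → rt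
Reagents that add atoms: N,N-dimethylformamide, CN(C)C=O
Why: α-Lithiation of the cyclic enol ether and formylation, as in step 6.

Step 20
Reactants: 35 (2R,3R)-3-methyl-2-[(triisopropylsilyloxy)methyl]-3,4-dihydro-2H-pyran-6-carbaldehyde
Product: 37 (2R,3R)-5-bromo-3-methyl-2-[(triisopropylsilyloxy)methyl]-3,4-dihydro-2H-pyran-6-carbaldehyde, via dibromide 36 (not isolated)
Conditions: Br2, CH2Cl2, −78 °C; then Et3N, −78 °C → rt
Reagents that add atoms: bromine, BrBr
Why: Bromination–dehydrobromination of the α-alkoxy enal, as in step 7.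

Step 21
Reactants: 37 (2R,3R)-5-bromo-3-methyl-2-[(triisopropylsilyloxy)methyl]-3,4-dihydro-2H-pyran-6-carbaldehyde
Product: 39 (2R,3R)-5-acetyl-3-methyl-2-[(triisopropylsilyloxy)methyl]-3,4-dihydro-2H-pyran-6-carbaldehyde, via ethoxyvinyl enal 38 (not isolated)
Conditions: tributyl(1-ethoxyvinyl)stannane, Pd(PPh3)4 (5 mol %), CuI (10 mol %), toluene, 90 °C; then 1 M HCl, THF, 0 °C → rt
Reagents that add atoms: tributyl(1-ethoxyvinyl)stannane, CCCC[Sn](CCCC)(CCCC)C(=C)OCC; water, O
Why: Stille coupling and enol-ether hydrolysis, as in step 8.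

Step 22
Reactants: 39 (2R,3R)-5-acetyl-3-methyl-2-[(triisopropylsilyloxy)methyl]-3,4-dihydro-2H-pyran-6-carbaldehyde; 2 dimethyl (1-methoxy-2-oxopropyl)phosphonate
Product: 42 (2R,3R)-8-methoxy-3,5-dimethyl-2-[(triisopropylsilyloxy)methyl]-3,4-dihydrocyclohepta[b]pyran-7(2H)-one, via dienone 40 (not isolated), via aldol adduct 41 (not isolated)
Conditions: LiCl, DBU, MeCN, 0 °C → rt; then 50 °C
Reagents that add atoms: none
Why: Proposed new method: the same sequence as in step 9 — Horner–Wadsworth–Emmons olefination of the formyl group by the chelated anion of 2, chelation-directed soft enolisation of the new α-methoxy methyl ketone, 7-(enolendo)-exo-trig aldol addition to the acetyl group and aromatising dehydration — with the double aldol route to benzotropolones and tandem olefination/aldol annulations as the closest known reaction types. C2 and C3 carry no acidic hydrogen and should be unaffected.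

Step 23
Reactants: 42 (2R,3R)-8-methoxy-3,5-dimethyl-2-[(triisopropylsilyloxy)methyl]-3,4-dihydrocyclohepta[b]pyran-7(2H)-one
Product: 43 (2R,3R)-2-(hydroxymethyl)-8-methoxy-3,5-dimethyl-3,4-dihydrocyclohepta[b]pyran-7(2H)-one
Conditions: TBAF, AcOH, THF, 0 °C → rt
Reagents that add atoms: none
Why: Buffered fluoride cleavage of the silyl ether, as in step 10.

Step 24
Reactants: 43 (2R,3R)-2-(hydroxymethyl)-8-methoxy-3,5-dimethyl-3,4-dihydrocyclohepta[b]pyran-7(2H)-one
Product: 44 (2R,3R)-8-methoxy-3,5-dimethyl-7-oxo-2,3,4,7-tetrahydrocyclohepta[b]pyran-2-carbaldehyde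
Conditions: Dess–Martin periodinane, NaHCO3, CH2Cl2, 0 °C → rt
Reagents that add atoms: none
Why: Buffered Dess–Martin oxidation, as in step 11; the aldehyde is used at once to avoid epimerisation at C2.

Step 25
Reactants: 44 (2R,3R)-8-methoxy-3,5-dimethyl-7-oxo-2,3,4,7-tetrahydrocyclohepta[b]pyran-2-carbaldehyde
Product: 45 (2R,3R)-2-[(E)-2-iodoethenyl]-8-methoxy-3,5-dimethyl-3,4-dihydrocyclohepta[b]pyran-7(2H)-one
Conditions: CHI3, CrCl2, THF/dioxane, 0 °C → rt
Reagents that add atoms: iodoform, IC(I)I
Why: Takai iodo-olefination: the gem-dichromium species from iodoform and divalent chromium adds to the aldehyde and eliminates to the (E)-alkenyl iodide under non-basic conditions.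

Step 26
Reactants: 24 (2R)-8-methoxy-5-methyl-2-[(E)-2-(tributylstannyl)ethenyl]-3,4-dihydrocyclohepta[b]pyran-7(2H)-one; 45 (2R,3R)-2-[(E)-2-iodoethenyl]-8-methoxy-3,5-dimethyl-3,4-dihydrocyclohepta[b]pyran-7(2H)-one
Product: 46 (2R,3R)-8-methoxy-2-{(1E,3E)-4-[(2R)-8-methoxy-5-methyl-7-oxo-2,3,4,7-tetrahydrocyclohepta[b]pyran-2-yl]buta-1,3-dien-1-yl}-3,5-dimethyl-3,4-dihydrocyclohepta[b]pyran-7(2H)-one
Conditions: CuTC [copper thiophene-2-carboxylate, Cu(O2CC4H3S), monovalent copper], NMP, 0 °C → rt
Reagents that add atoms: none
Why: Copper-mediated Stille-type coupling: tin-to-copper transmetallation and coupling with the alkenyl iodide proceed with retention of both alkene geometries. No palladium is present, so the allylic C2–O bonds cannot ionise to π-allyl complexes.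

Step 27
Reactants: 46 (2R,3R)-8-methoxy-2-{(1E,3E)-4-[(2R)-8-methoxy-5-methyl-7-oxo-2,3,4,7-tetrahydrocyclohepta[b]pyran-2-yl]buta-1,3-dien-1-yl}-3,5-dimethyl-3,4-dihydrocyclohepta[b]pyran-7(2H)-one
Product: 47 CNP0332980.1, (2R,3R)-8-hydroxy-2-{(1E,3E)-4-[(2R)-8-hydroxy-5-methyl-7-oxo-2,3,4,7-tetrahydrocyclohepta[b]pyran-2-yl]buta-1,3-dien-1-yl}-3,5-dimethyl-3,4-dihydrocyclohepta[b]pyran-7(2H)-one
Conditions: LiOH, THF/H2O, 50 °C; then NaH2PO4 buffer to pH 5
Reagents that add atoms: water, O
Why: Hydrolysis of the 2-methoxytropones as vinylogous esters: hydroxide adds to C8 and expels methoxide (addition–elimination), and the tropolonate formed is inert to further attack. Buffered acidification keeps acid away from the dienylic ethers, and no stereocentre is involved.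

## Compound list

1 | dimethyl (1-diazo-2-oxopropyl)phosphonate | CC(=O)C(=[N+]=[N-])P(=O)(OC)OC | starting material
2 | dimethyl (1-methoxy-2-oxopropyl)phosphonate (racemic) | COC(C(C)=O)P(=O)(OC)OC | intermediate
3 | (S)-glycidol | OC[C@H]1CO1 | starting material
4 | triisopropylsilyl (R)-glycidyl ether | CC(C)[Si](C(C)C)(C(C)C)OC[C@H]1CO1 | intermediate
5 | (R)-1-(triisopropylsilyloxy)pent-4-en-2-ol | CC(C)[Si](C(C)C)(C(C)C)OC[C@H](O)CC=C | intermediate
6 | (R)-5-hydroxy-6-(triisopropylsilyloxy)hexanal | CC(C)[Si](C(C)C)(C(C)C)OC[C@H](O)CCCC=O | intermediate (not isolated)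
7 | (6R)-6-[(triisopropylsilyloxy)methyl]tetrahydro-2H-pyran-2-ol (anomer mixture) | CC(C)[Si](C(C)C)(C(C)C)OC[C@H]1CCCC(O)O1 | intermediate
8 | (6R)-6-[(triisopropylsilyloxy)methyl]tetrahydro-2H-pyran-2-yl methanesulfonate | CC(C)[Si](C(C)C)(C(C)C)OC[C@H]1CCCC(OS(C)(=O)=O)O1 | intermediate (not isolated)
9 | (R)-2-[(triisopropylsilyloxy)methyl]-3,4-dihydro-2H-pyran | CC(C)[Si](C(C)C)(C(C)C)OC[C@H]1CCC=CO1 | intermediate
10 | (2R)-6-lithio-2-[(triisopropylsilyloxy)methyl]-3,4-dihydro-2H-pyran | CC(C)[Si](C(C)C)(C(C)C)OC[C@H]1CCC=C([Li])O1 | intermediate (not isolated)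
11 | (2R)-2-[(triisopropylsilyloxy)methyl]-3,4-dihydro-2H-pyran-6-carbaldehyde | CC(C)[Si](C(C)C)(C(C)C)OC[C@H]1CCC=C(C=O)O1 | intermediate
12 | (6R)-2,3-dibromo-6-[(triisopropylsilyloxy)methyl]tetrahydro-2H-pyran-2-carbaldehyde (isomer mixture at C2, C3) | CC(C)[Si](C(C)C)(C(C)C)OC[C@H]1CCC(Br)C(Br)(C=O)O1 | intermediate (not isolated)
13 | (2R)-5-bromo-2-[(triisopropylsilyloxy)methyl]-3,4-dihydro-2H-pyran-6-carbaldehyde | CC(C)[Si](C(C)C)(C(C)C)OC[C@H]1CCC(Br)=C(C=O)O1 | intermediate
14 | (2R)-5-(1-ethoxyvinyl)-2-[(triisopropylsilyloxy)methyl]-3,4-dihydro-2H-pyran-6-carbaldehyde | CC(C)[Si](C(C)C)(C(C)C)OC[C@H]1CCC(C(=C)OCC)=C(C=O)O1 | intermediate (not isolated)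
15 | (2R)-5-acetyl-2-[(triisopropylsilyloxy)methyl]-3,4-dihydro-2H-pyran-6-carbaldehyde | CC(C)[Si](C(C)C)(C(C)C)OC[C@H]1CCC(C(C)=O)=C(C=O)O1 | intermediate
16 | (2R)-5-acetyl-6-[(E)-2-methoxy-3-oxobut-1-enyl]-2-[(triisopropylsilyloxy)methyl]-3,4-dihydro-2H-pyran (the cyclising alkene isomer is drawn) | CC(C)[Si](C(C)C)(C(C)C)OC[C@H]1CCC(C(C)=O)=C(/C=C(/OC)C(C)=O)O1 | intermediate (not isolated)
17 | (2R)-5-hydroxy-8-methoxy-5-methyl-2-[(triisopropylsilyloxy)methyl]-3,4,5,6-tetrahydrocyclohepta[b]pyran-7(2H)-one (epimers at C5) | CC(C)[Si](C(C)C)(C(C)C)OC[C@H]1CCC2=C(C=C(OC)C(=O)CC2(C)O)O1 | intermediate (not isolated)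
18 | (2R)-8-methoxy-5-methyl-2-[(triisopropylsilyloxy)methyl]-3,4-dihydrocyclohepta[b]pyran-7(2H)-one | CC(C)[Si](C(C)C)(C(C)C)OC[C@H]1CCc2c(C)cc(=O)c(OC)cc2O1 | intermediate
19 | (2R)-2-(hydroxymethyl)-8-methoxy-5-methyl-3,4-dihydrocyclohepta[b]pyran-7(2H)-one | OC[C@H]1CCc2c(C)cc(=O)c(OC)cc2O1 | intermediate
20 | (2R)-8-methoxy-5-methyl-7-oxo-2,3,4,7-tetrahydrocyclohepta[b]pyran-2-carbaldehyde | O=C[C@H]1CCc2c(C)cc(=O)c(OC)cc2O1 | intermediate
21 | dibromomethane | BrCBr | starting material
22 | dibromomethyllithium | [Li]C(Br)Br | intermediate (not isolated)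
23 | tributyl(dibromomethyl)stannane | CCCC[Sn](CCCC)(CCCC)C(Br)Br | intermediate
24 | (2R)-8-methoxy-5-methyl-2-[(E)-2-(tributylstannyl)ethenyl]-3,4-dihydrocyclohepta[b]pyran-7(2H)-one | CCCC[Sn](CCCC)(CCCC)/C=C/[C@H]1CCc2c(C)cc(=O)c(OC)cc2O1 | intermediate
25 | (Z)-but-2-ene-1,4-diol | OC/C=C\CO | starting material
26 | (Z)-1,4-bis(triisopropylsilyloxy)but-2-ene | CC(C)[Si](C(C)C)(C(C)C)OC/C=C\CO[Si](C(C)C)(C(C)C)C(C)C | intermediate
27 | 3,5-bis[(triisopropylsilyloxy)methyl]-1,2,4-trioxolane | CC(C)[Si](C(C)C)(C(C)C)OCC1OOC(CO[Si](C(C)C)(C(C)C)C(C)C)O1 | intermediate (not isolated)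
28 | (triisopropylsilyloxy)acetaldehyde | CC(C)[Si](C(C)C)(C(C)C)OCC=O | intermediate
29 | (2R,3R)-3-methyl-1-(triisopropylsilyloxy)pent-4-en-2-ol | C=C[C@@H](C)[C@@H](O)CO[Si](C(C)C)(C(C)C)C(C)C | intermediate
30 | (4R,5R)-5-hydroxy-4-methyl-6-(triisopropylsilyloxy)hexanal | O=CCC[C@@H](C)[C@@H](O)CO[Si](C(C)C)(C(C)C)C(C)C | intermediate (not isolated)
31 | (5R,6R)-5-methyl-6-[(triisopropylsilyloxy)methyl]tetrahydro-2H-pyran-2-ol (anomer mixture) | CC(C)[Si](C(C)C)(C(C)C)OC[C@@H]1OC(O)CC[C@H]1C | intermediate
32 | (5R,6R)-5-methyl-6-[(triisopropylsilyloxy)methyl]tetrahydro-2H-pyran-2-yl methanesulfonate | CC(C)[Si](C(C)C)(C(C)C)OC[C@@H]1OC(OS(C)(=O)=O)CC[C@H]1C | intermediate (not isolated)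
33 | (2R,3R)-3-methyl-2-[(triisopropylsilyloxy)methyl]-3,4-dihydro-2H-pyran | CC(C)[Si](C(C)C)(C(C)C)OC[C@@H]1OC=CC[C@H]1C | intermediate
34 | (2R,3R)-6-lithio-3-methyl-2-[(triisopropylsilyloxy)methyl]-3,4-dihydro-2H-pyran | CC(C)[Si](C(C)C)(C(C)C)OC[C@@H]1OC([Li])=CC[C@H]1C | intermediate (not isolated)
35 | (2R,3R)-3-methyl-2-[(triisopropylsilyloxy)methyl]-3,4-dihydro-2H-pyran-6-carbaldehyde | CC(C)[Si](C(C)C)(C(C)C)OC[C@@H]1OC(C=O)=CC[C@H]1C | intermediate
36 | (5R,6R)-2,3-dibromo-5-methyl-6-[(triisopropylsilyloxy)methyl]tetrahydro-2H-pyran-2-carbaldehyde (isomer mixture at C2, C3) | CC(C)[Si](C(C)C)(C(C)C)OC[C@@H]1OC(Br)(C=O)C(Br)C[C@H]1C | intermediate (not isolated)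
37 | (2R,3R)-5-bromo-3-methyl-2-[(triisopropylsilyloxy)methyl]-3,4-dihydro-2H-pyran-6-carbaldehyde | CC(C)[Si](C(C)C)(C(C)C)OC[C@@H]1OC(C=O)=C(Br)C[C@H]1C | intermediate
38 | (2R,3R)-5-(1-ethoxyvinyl)-3-methyl-2-[(triisopropylsilyloxy)methyl]-3,4-dihydro-2H-pyran-6-carbaldehyde | CC(C)[Si](C(C)C)(C(C)C)OC[C@@H]1OC(C=O)=C(C(=C)OCC)C[C@H]1C | intermediate (not isolated)
39 | (2R,3R)-5-acetyl-3-methyl-2-[(triisopropylsilyloxy)methyl]-3,4-dihydro-2H-pyran-6-carbaldehyde | CC(C)[Si](C(C)C)(C(C)C)OC[C@@H]1OC(C=O)=C(C(C)=O)C[C@H]1C | intermediate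
40 | (2R,3R)-5-acetyl-6-[(E)-2-methoxy-3-oxobut-1-enyl]-3-methyl-2-[(triisopropylsilyloxy)methyl]-3,4-dihydro-2H-pyran (the cyclising alkene isomer is drawn) | CC(C)[Si](C(C)C)(C(C)C)OC[C@@H]1OC(/C=C(/OC)C(C)=O)=C(C(C)=O)C[C@H]1C | intermediate (not isolated)
41 | (2R,3R)-5-hydroxy-8-methoxy-3,5-dimethyl-2-[(triisopropylsilyloxy)methyl]-3,4,5,6-tetrahydrocyclohepta[b]pyran-7(2H)-one (epimers at C5) | CC(C)[Si](C(C)C)(C(C)C)OC[C@@H]1OC2=C(C[C@H]1C)C(C)(O)CC(=O)C(OC)=C2 | intermediate (not isolated)
42 | (2R,3R)-8-methoxy-3,5-dimethyl-2-[(triisopropylsilyloxy)methyl]-3,4-dihydrocyclohepta[b]pyran-7(2H)-one | Cc1cc(=O)c(OC)cc2c1C[C@@H](C)[C@H](CO[Si](C(C)C)(C(C)C)C(C)C)O2 | intermediate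
43 | (2R,3R)-2-(hydroxymethyl)-8-methoxy-3,5-dimethyl-3,4-dihydrocyclohepta[b]pyran-7(2H)-one | Cc1cc(=O)c(OC)cc2c1C[C@@H](C)[C@H](CO)O2 | intermediate
44 | (2R,3R)-8-methoxy-3,5-dimethyl-7-oxo-2,3,4,7-tetrahydrocyclohepta[b]pyran-2-carbaldehyde | Cc1cc(=O)c(OC)cc2c1C[C@@H](C)[C@H](C=O)O2 | intermediate
45 | (2R,3R)-2-[(E)-2-iodoethenyl]-8-methoxy-3,5-dimethyl-3,4-dihydrocyclohepta[b]pyran-7(2H)-one | Cc1cc(=O)c(OC)cc2c1C[C@@H](C)[C@H](/C=C/I)O2 | intermediate
46 | bis(methyl ether) of the target, (2R,3R)-8-methoxy-2-{(1E,3E)-4-[(2R)-8-methoxy-5-methyl-7-oxo-2,3,4,7-tetrahydrocyclohepta[b]pyran-2-yl]buta-1,3-dien-1-yl}-3,5-dimethyl-3,4-dihydrocyclohepta[b]pyran-7(2H)-one | Cc1cc(=O)c(OC)cc2c1C[C@@H](C)[C@H](/C=C/C=C/[C@H]1CCc3c(C)cc(=O)c(OC)cc3O1)O2 | intermediate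
47 | CNP0332980.1 | Cc1cc(=O)c(O)cc2c1C[C@@H](C)[C@H](/C=C/C=C/[C@H]1CCc3c(C)cc(=O)c(O)cc3O1)O2 | target

## Step count and least certain steps

Total: 27 steps. Longest linear sequence: 14 steps (steps 14–27, from 25 through the left half to 47). The right half takes 13 steps (2–11, 13, 26, 27); steps 1 and 12 prepare reagents 2 and 23.

**Step 9 (key step, new method).**
- What may go wrong: the acetyl group may enolise and add to the new ketone instead of the reverse, which would give a constitutionally isomeric tropone; the olefin may fail to reach the geometry that can cyclise; or the base may degrade the keto aldehyde by self-condensation or strip the acetyl group from 2 by retro-Claisen cleavage.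
- Fallback (known chemistry), from 14 to 18: 14 is isolated by leaving out the acid treatment of step 8. Horner–Wadsworth–Emmons reaction of 14 with 2 (LiCl, DBU, MeCN) should give (2R)-5-(1-ethoxyvinyl)-6-[(E)-2-methoxy-3-oxobut-1-enyl]-2-[(triisopropylsilyloxy)methyl]-3,4-dihydro-2H-pyran F1. Its only ketone is the one that must become the donor. Kinetic silylation (LiN(SiMe3)2, TBSCl, THF, −78 °C) should give the silyl dienol ether (2R)-6-[(1E)-3-(tert-butyldimethylsilyloxy)-2-methoxybuta-1,3-dienyl]-5-(1-ethoxyvinyl)-2-[(triisopropylsilyloxy)methyl]-3,4-dihydro-2H-pyran F2. A catalytic Brønsted acid (HNTf2, CH2Cl2, −40 °C) then protonates the ethoxyvinyl group to an oxocarbenium ion, which the silyl enol ether captures (Mukaiyama-type addition); loss of the ethoxysilane aromatises the ring to 18. The acetyl carbon is never present as a ketone alongside a second enolisable methyl ketone, so the regiochemistry is fixed by structure.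

**Step 22 (new method).**
- What may go wrong: the same loss of donor selectivity and failure of ring closure as in step 9.
- Fallback, from 38 to 42: Horner–Wadsworth–Emmons reaction of 38 (isolated without the acid treatment of step 21) with 2 should give (2R,3R)-5-(1-ethoxyvinyl)-6-[(E)-2-methoxy-3-oxobut-1-enyl]-3-methyl-2-[(triisopropylsilyloxy)methyl]-3,4-dihydro-2H-pyran F3. Silylation as above should give (2R,3R)-6-[(1E)-3-(tert-butyldimethylsilyloxy)-2-methoxybuta-1,3-dienyl]-5-(1-ethoxyvinyl)-3-methyl-2-[(triisopropylsilyloxy)methyl]-3,4-dihydro-2H-pyran F4, and acid-triggered cyclisation with loss of the ethoxysilane should give 42.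

**Step 7.**
- What may go wrong: the elimination may stall at the dibromide or take the other direction (loss of HBr toward C4), because the hydrogen to be removed is not acidified by the aldehyde; bromine may also oxidise the aldehyde.
- Fallback, from 9 to 15, with the order of events changed: bromination–dehydrobromination of the plain enol ether 9 (Br2, CH2Cl2, −78 °C; then Et3N), a well-known reaction of dihydropyrans, should give (R)-5-bromo-2-[(triisopropylsilyloxy)methyl]-3,4-dihydro-2H-pyran F5. Stille coupling with tributyl(1-ethoxyvinyl)stannane (Pd(PPh3)4, toluene, 90 °C) should give (R)-5-(1-ethoxyvinyl)-2-[(triisopropylsilyloxy)methyl]-3,4-dihydro-2H-pyran F6. α-Lithiation and formylation (t-BuLi, THF; DMF) then give 14, which is hydrolysed as in step 8 to 15.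

**Step 20.**
- What may go wrong: the same stalled or misdirected elimination as in step 7, here next to the C3 methyl group.
- Fallback, from 33 to 39: bromination–dehydrobromination of 33 should give (2R,3R)-5-bromo-3-methyl-2-[(triisopropylsilyloxy)methyl]-3,4-dihydro-2H-pyran F7. Stille coupling should give (2R,3R)-5-(1-ethoxyvinyl)-3-methyl-2-[(triisopropylsilyloxy)methyl]-3,4-dihydro-2H-pyran F8. Lithiation and formylation then give 38, and hydrolysis gives 39.

**Step 26.**
- What may go wrong: homocoupling or protodestannylation of the stannane, and sequestration of copper by the methoxytropone carbonyls, which would slow the transmetallation.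
- Fallback, from 20 and 45 to 46, with boron in place of tin: boryl olefination of 20 (Cl2CHB(pin), CrCl2, LiI, THF) should give the alkenylboronate (2R)-8-methoxy-5-methyl-2-[(E)-2-(4,4,5,5-tetramethyl-1,3,2-dioxaborolan-2-yl)ethenyl]-3,4-dihydrocyclohepta[b]pyran-7(2H)-one F9. A fast room-temperature Suzuki–Miyaura coupling with 45 (PdCl2(dppf), K3PO4, THF/H2O) should give 46. The contact time with palladium is kept short so that oxidative addition to the alkenyl iodide outruns ionisation of the allylic ethers.

**Step 27.**
- What may go wrong: ring contraction of a methoxytropone toward a benzoate under hydroxide, incomplete hydrolysis of the second ether, or ionisation of the dienylic C2–O bonds on acidification.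
- Fallback, from 46 to 47: the O–CH3 bonds are cleaved instead of the ring C–O bonds, by SN2 attack of chloride on the methyl groups (LiCl, DMF, 120 °C), followed by buffered work-up. No new intermediate is formed.

## Further compounds

F1 | step 9 | (2R)-5-(1-ethoxyvinyl)-6-[(E)-2-methoxy-3-oxobut-1-enyl]-2-[(triisopropylsilyloxy)methyl]-3,4-dihydro-2H-pyran | CC(C)[Si](C(C)C)(C(C)C)OC[C@H]1CCC(C(=C)OCC)=C(/C=C(/OC)C(C)=O)O1
F2 | step 9 | (2R)-6-[(1E)-3-(tert-butyldimethylsilyloxy)-2-methoxybuta-1,3-dienyl]-5-(1-ethoxyvinyl)-2-[(triisopropylsilyloxy)methyl]-3,4-dihydro-2H-pyran | CC(C)[Si](C(C)C)(C(C)C)OC[C@H]1CCC(C(=C)OCC)=C(/C=C(/OC)C(=C)O[Si](C)(C)C(C)(C)C)O1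
F3 | step 22 | (2R,3R)-5-(1-ethoxyvinyl)-6-[(E)-2-methoxy-3-oxobut-1-enyl]-3-methyl-2-[(triisopropylsilyloxy)methyl]-3,4-dihydro-2H-pyran | CC(C)[Si](C(C)C)(C(C)C)OC[C@@H]1OC(/C=C(/OC)C(C)=O)=C(C(=C)OCC)C[C@H]1C
F4 | step 22 | (2R,3R)-6-[(1E)-3-(tert-butyldimethylsilyloxy)-2-methoxybuta-1,3-dienyl]-5-(1-ethoxyvinyl)-3-methyl-2-[(triisopropylsilyloxy)methyl]-3,4-dihydro-2H-pyran | CC(C)[Si](C(C)C)(C(C)C)OC[C@@H]1OC(/C=C(/OC)C(=C)O[Si](C)(C)C(C)(C)C)=C(C(=C)OCC)C[C@H]1C
F5 | step 7 | (R)-5-bromo-2-[(triisopropylsilyloxy)methyl]-3,4-dihydro-2H-pyran | CC(C)[Si](C(C)C)(C(C)C)OC[C@H]1CCC(Br)=CO1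
F6 | step 7 | (R)-5-(1-ethoxyvinyl)-2-[(triisopropylsilyloxy)methyl]-3,4-dihydro-2H-pyran | CC(C)[Si](C(C)C)(C(C)C)OC[C@H]1CCC(C(=C)OCC)=CO1
F7 | step 20 | (2R,3R)-5-bromo-3-methyl-2-[(triisopropylsilyloxy)methyl]-3,4-dihydro-2H-pyran | CC(C)[Si](C(C)C)(C(C)C)OC[C@@H]1OC=C(Br)C[C@H]1C
F8 | step 20 | (2R,3R)-5-(1-ethoxyvinyl)-3-methyl-2-[(triisopropylsilyloxy)methyl]-3,4-dihydro-2H-pyran | CC(C)[Si](C(C)C)(C(C)C)OC[C@@H]1OC=C(C(=C)OCC)C[C@H]1C
F9 | step 26 | (2R)-8-methoxy-5-methyl-2-[(E)-2-(4,4,5,5-tetramethyl-1,3,2-dioxaborolan-2-yl)ethenyl]-3,4-dihydrocyclohepta[b]pyran-7(2H)-one | CC1(C)OB(/C=C/[C@H]2CCc3c(C)cc(=O)c(OC)cc3O2)OC1(C)C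
F0 | step 27 | none | none
A1 | alternative 1 | dienyl diacid carrying all three stereocentres | OC(=O)[C@@H](C)[C@H](/C=C/C=C/[C@H](Oc1cc(OC)c(=O)cc(C)c1Br)CC(=O)O)Oc1cc(OC)c(=O)cc(C)c1Br
A2 | alternative 2 | left pyran with (E)-2-(trimethylsilyl)ethenyl group at C2 | Cc1cc(=O)c(OC)cc2c1C[C@@H](C)[C@H](/C=C/[Si](C)(C)C)O2
A3 | alternative 3 | target bis(methyl ether), identical with 46 | Cc1cc(=O)c(OC)cc2c1C[C@@H](C)[C@H](/C=C/C=C/[C@H]1CCc3c(C)cc(=O)c(OC)cc3O1)O2
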